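**Retrosynthetic overview**

1. Target 25 ⇐ 22 by ozonolysis of the C5 vinyl group (masked C6 aldehyde); 22 ⇐ 20 by C–O bond formation, a 15-OH-directed epoxidation of the C16=C17 methylene.
2. 20 (ring D) ⇐ propargylic alcohol 17 by 5-exo radical enyne cyclisation; 17 ⇐ acid 11 by acyl Sonogashira coupling and asymmetric ynone reduction (sets C15).
3. 11 (ring C, C8 and C9) ⇐ spiro-lactone acid 9 + buta-1,3-diene (Diels–Alder).
4. 9 (ring B, C10) ⇐ formyl enone 5 + methoxymethylene Meldrum's acid: the lactone acyl C–O bond is the key disconnection, closed in a new one-flask annulation.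
5. 5 ⇐ 3 ⇐ dienone 1 (Rh-catalysed desymmetrising vinylation sets C5). Ring order: A → B (lactone) → C → D → epoxide.

Assumption: locants C1–C20 in descriptive names are ent-kaurane numbers (lactone ring = C10–C20–O–C7–C8–C9; the C5 vinyl group is the masked C6 aldehyde), and dienone 1 is bought (otherwise one IBX or DDQ dehydrogenation from 4,4-dimethylcyclohex-2-enone).

**Route**

Step 1
Reactants: 1 4,4-dimethylcyclohexa-2,5-dien-1-one; 2 potassium trifluoro(vinyl)borate
Product: 3 (5R)-5-ethenyl-4,4-dimethylcyclohex-2-en-1-one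
Conditions: [Rh(cod)2]PF6 (3 mol %), (R)-BINAP (3.3 mol %), 2 (1.3 equiv), PhMe/H2O 4:1, 100 °C
Reagents that add atoms: potassium trifluoro(vinyl)borate C=C[B-](F)(F)F.[K+]
Why: Rh(I)/BINAP asymmetric 1,4-addition (Hayashi–Miyaura type) desymmetrises the prochiral dienone: with (R)-BINAP vinyl goes to the enantiotopic face that gives 5R (opposite sense to the (S)-BINAP → (S)-3-arylcyclohexanone rule), the Rh enolate is protonated by water, and the remaining, more hindered enone reacts much more slowly, so mono-addition dominates.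

Step 2
Reactants: 3 (5R)-5-ethenyl-4,4-dimethylcyclohex-2-en-1-one; 4 ethyl formate
Product: 5 (5R,6Z)-5-ethenyl-6-(hydroxymethylidene)-4,4-dimethylcyclohex-2-en-1-one
Conditions: NaH (1.2 equiv), HCO2Et (3 equiv), EtOH (cat.), THF, 0 °C → rt; 1 M HCl
Reagents that add atoms: ethyl formate CCOC=O
Why: Crossed Claisen formylation: C6 (kaurane C10) is the only enolisable position of 3 (C2–H is vinylic, C4 is quaternary), so the chelated Z-enol of the β-keto aldehyde forms regiospecifically and C5 is untouched.

Step 3
Reactants: 5 (5R,6Z)-5-ethenyl-6-(hydroxymethylidene)-4,4-dimethylcyclohex-2-en-1-one; 6 5-(methoxymethylidene)-2,2-dimethyl-1,3-dioxane-4,6-dione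
Product: 9 (6S,11R)-11-ethenyl-10,10-dimethyl-3,7-dioxo-2-oxaspiro[5.5]undeca-4,8-diene-4-carboxylic acid, via methoxy Meldrum adduct 7 (not isolated), via hydroxymethyl Meldrum adduct 8 (not isolated)
Conditions: NaH (1.05 equiv), THF, 0 °C; 6 (1.1 equiv), −40 → 0 °C; NaBH4 (1.0 equiv), EtOH, −78 °C; 1 M HCl; then TsOH·H2O (10 mol %), PhMe, 50 °C
Reagents that add atoms: 5-(methoxymethylidene)-2,2-dimethyl-1,3-dioxane-4,6-dione COC=C1C(=O)OC(C)(C)OC1=O
Why: Proposed new method: a one-flask vinylic-substitution / masked-alkylidene reduction / acyl-transfer lactonisation, in which the sodium enolate of 5 adds through C10 to the methoxymethylene carbon of 6 anti to the C5 vinyl group (setting the C10 quaternary centre with CHO cis to vinyl), the resulting β-methoxy Meldrum's enolate 7 is not a Michael acceptor and binds the methoxide, so it survives NaBH4 while the aldehyde is reduced to 8, and on acidification methanol is lost and the new primary alcohol attacks the cis-disposed dioxanedione carbonyl, expelling acetone to close the δ-lactone C–O bond and free the C8 carboxylic acid; the closest known reactions are vinylic substitution of alkoxymethylene Meldrum's acids by carbon nucleophiles and the Knoevenagel/lactonisation of salicylaldehydes with Meldrum's acid to coumarin-3-carboxylic acids.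

Step 4
Reactants: 9 (6S,11R)-11-ethenyl-10,10-dimethyl-3,7-dioxo-2-oxaspiro[5.5]undeca-4,8-diene-4-carboxylic acid; 10 buta-1,3-diene
Product: 11 Diels–Alder acid (5R,8S,9S,10S): ring C fused across C8–C9 with a C12=C13 alkene and the C8 CO2H cis to H-9
Conditions: buta-1,3-diene (10 equiv), BHT (cat.), PhMe, 90 °C, sealed tube
Reagents that add atoms: buta-1,3-diene C=CC=C
Why: Thermal Diels–Alder reaction of a doubly activated, internally hydrogen-bonded alkylidene-malonate-type dienophile: butadiene adds suprafacially to C8=C9 (CO2H and H-9 stay cis) from the lactone face next to the flat C1 carbonyl and away from the C5 vinyl/CMe2 side, which sets 8S and 9S, while the A-ring enone and the vinyl group are poor dienophiles and 90 °C is below the decarboxylation temperature of the quaternary malonic half-acid.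

Step 5
Reactants: 11 Diels–Alder acid; 12 oxalyl chloride; 13 ethynyltrimethylsilane
Product: 15 TMS-ynone (5R,8S,9S,10S) with C8–C(=O)–C≡C–SiMe3, via acid chloride 14 (not isolated)
Conditions: (COCl)2 (1.2 equiv), DMF (cat.), CH2Cl2, 0 °C → rt, evaporate; then 13 (1.3 equiv), PdCl2(PPh3)2 (2 mol %), CuI (4 mol %), Et3N (1.3 equiv), THF, rt
Reagents that add atoms: ethynyltrimethylsilane C#C[Si](C)(C)C
Why: Acid chloride formation (no α-hydrogen, so no ketene) followed by Pd/Cu acyl Sonogashira coupling, which turns even pivaloyl-type chlorides into ynones under neutral conditions that the lactone, enone and alkenes tolerate.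

Step 6
Reactants: 15 TMS-ynone
Product: 17 propargylic alcohol (5R,8S,9S,10S,15R) with C8–CH(OH)–C≡CH, via silylated propargylic alcohol 16 (not isolated)
Conditions: RuCl[(S,S)-TsDPEN](p-cymene) (2 mol %), i-PrOH, rt; then K2CO3 (0.2 equiv), MeOH, 0 °C
Reagents that add atoms: none
Why: Noyori asymmetric transfer hydrogenation of the ynone (alkyne as the π-directing group, far more reactive than the hindered enone ketone) with the (S,S)-catalyst, matched with the Felkin–Anh preference of the α-quaternary β-keto lactone, gives the 15R carbinol (15S by CIP while silylated; the OH will end up anti to the C14 bridge), and carbonate-catalysed methanolysis removes the C-silyl group.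

Step 7
Reactants: 17 propargylic alcohol; 18 tributyltin hydride
Product: 20 tetracyclic allylic alcohol (5R,8S,9S,10S,13R,15R) with exocyclic C16=C17 and 15-OH anti to the C14 bridge, via vinylstannane 19 (not isolated)
Conditions: Bu3SnH (1.5 equiv), AIBN (0.2 equiv), PhH (0.03 M), 80 °C; then TsOH·H2O (1.5 equiv), CH2Cl2, 0 °C
Reagents that add atoms: none
Why: Stork-type radical enyne cyclisation: Bu3Sn• adds to the terminal alkyne carbon, the C16 vinyl radical closes 5-exo-trig onto C13 of the C12=C13 alkene (kinetic bicyclo[3.2.1] mode, favoured by a high stannane concentration; C13 can only be bridged from the face of C15, giving 13R), C12• takes H from the stannane, and acid protodestannylation of 19 reveals the exocyclic methylene.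

Step 8
Reactants: 20 tetracyclic allylic alcohol; 21 tert-butyl hydroperoxide
Product: 22 epoxy alcohol (5R,8S,9S,10S,13R,15S,16S) with the 16,17-epoxide oxygen syn to 15-OH and C5 still vinyl
Conditions: VO(acac)2 (5 mol %), t-BuOOH (1.5 equiv, decane), CH2Cl2, 0 °C → rt
Reagents that add atoms: tert-butyl hydroperoxide CC(C)(C)OO
Why: Hydroxyl-directed vanadium-catalysed epoxidation (Sharpless VO(acac)2/TBHP): the C15 vanadate delivers oxygen to the C16=C17 face syn to the 15-OH, setting 16S, while the electron-poor enone and the isolated vinyl group are not epoxidised.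

Step 9
Reactants: 22 epoxy alcohol; 23 ozone
Product: 25 target CNP0537841.1 (5R,8S,9S,10S,13R,15S,16S), via secondary ozonide 24 (not isolated)
Conditions: O3, CH2Cl2, −78 °C (Sudan III end-point); then Me2S (5 equiv), −78 °C → rt
Reagents that add atoms: ozone [O-][O+]=O
Why: Ozonolysis with reductive work-up: the monosubstituted vinyl group is the only electron-rich alkene left (the enone is deactivated and the indicator end-point prevents over-oxidation), so C5–CH=CH2 becomes C5–CHO without touching C5–H, the epoxide, the alcohol or the lactone.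

**Compound list**

1 | 4,4-dimethylcyclohexa-2,5-dien-1-one | CC1(C)C=CC(=O)C=C1 | starting material
2 | potassium trifluoro(vinyl)borate | C=C[B-](F)(F)F.[K+] | starting material
3 | (5R)-5-ethenyl-4,4-dimethylcyclohex-2-en-1-one | CC1(C)C=CC(=O)C[C@@H]1C=C | intermediate
4 | ethyl formate | CCOC=O | starting material
5 | (5R,6Z)-5-ethenyl-6-(hydroxymethylidene)-4,4-dimethylcyclohex-2-en-1-one (enol of the 6-formyl ketone) | CC1(C)C=CC(=O)/C(=C\O)[C@@H]1C=C | intermediate
6 | 5-(methoxymethylidene)-2,2-dimethyl-1,3-dioxane-4,6-dione (methoxymethylene Meldrum's acid) | COC=C1C(=O)OC(C)(C)OC1=O | starting material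
7 | 5-{[(1R,6R)-6-ethenyl-1-formyl-5,5-dimethyl-2-oxocyclohex-3-en-1-yl](methoxy)methyl}-2,2-dimethyl-1,3-dioxane-4,6-dione (sodium enolate in the flask; both epimers at CH(OMe)) | CC1(C)C=CC(=O)[C@@](C=O)(C(OC)C2C(=O)OC(C)(C)OC2=O)[C@@H]1C=C | intermediate
8 | 5-{[(1S,6R)-6-ethenyl-1-(hydroxymethyl)-5,5-dimethyl-2-oxocyclohex-3-en-1-yl](methoxy)methyl}-2,2-dimethyl-1,3-dioxane-4,6-dione | CC1(C)C=CC(=O)[C@@](CO)(C(OC)C2C(=O)OC(C)(C)OC2=O)[C@@H]1C=C | intermediate
9 | (6S,11R)-11-ethenyl-10,10-dimethyl-3,7-dioxo-2-oxaspiro[5.5]undeca-4,8-diene-4-carboxylic acid | CC1(C)C=CC(=O)[C@]2(COC(=O)C(C(=O)O)=C2)[C@@H]1C=C | intermediate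
10 | buta-1,3-diene | C=CC=C | starting material
11 | Diels–Alder acid (5R,8S,9S,10S): A-ring enone spiro at C10 to a cis-fused δ-lactone/cyclohex-12-ene, CO2H on C8 cis to H-9, vinyl on C5 | CC1(C)C=CC(=O)[C@]2(COC(=O)[C@@]3(C(=O)O)CC=CC[C@@H]23)[C@@H]1C=C | intermediate
12 | oxalyl chloride | ClC(=O)C(Cl)=O | starting material
13 | ethynyltrimethylsilane | C#C[Si](C)(C)C | starting material
14 | acid chloride of 11 (same geometry; 8R by CIP) | CC1(C)C=CC(=O)[C@]2(COC(=O)[C@@]3(C(Cl)=O)CC=CC[C@@H]23)[C@@H]1C=C | intermediate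
15 | TMS-ynone (5R,8S,9S,10S): C8–C(=O)–C≡C–SiMe3 | CC1(C)C=CC(=O)[C@]2(COC(=O)[C@@]3(C(=O)C#C[Si](C)(C)C)CC=CC[C@@H]23)[C@@H]1C=C | intermediate
16 | silylated propargylic alcohol (5R,8S,9S,10S,15S): C8–CH(OH)–C≡C–SiMe3 | CC1(C)C=CC(=O)[C@]2(COC(=O)[C@@]3([C@H](O)C#C[Si](C)(C)C)CC=CC[C@@H]23)[C@@H]1C=C | intermediate
17 | propargylic alcohol (5R,8S,9S,10S,15R): C8–CH(OH)–C≡CH | CC1(C)C=CC(=O)[C@]2(COC(=O)[C@@]3([C@H](O)C#C)CC=CC[C@@H]23)[C@@H]1C=C | intermediate
18 | tributyltin hydride | CCCC[SnH](CCCC)CCCC | starting material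
19 | vinylstannane (5R,8S,9S,10S,13R,15S): 17-tributylstannyl derivative of 20, E/Z mixture | CC1(C)C=CC(=O)[C@]2(COC(=O)[C@@]34C[C@@H](CC[C@@H]23)C(=C[Sn](CCCC)(CCCC)CCCC)[C@H]4O)[C@@H]1C=C | intermediate
20 | tetracyclic allylic alcohol (5R,8S,9S,10S,13R,15R): bicyclo[3.2.1]octane C/D rings, exocyclic C16=C17, 15-OH anti to the C14 bridge, vinyl on C5 | CC1(C)C=CC(=O)[C@]2(COC(=O)[C@@]34C[C@@H](CC[C@@H]23)C(=C)[C@H]4O)[C@@H]1C=C | intermediate
21 | tert-butyl hydroperoxide | CC(C)(C)OO | starting material
22 | epoxy alcohol (5R,8S,9S,10S,13R,15S,16S): 16,17-epoxide of 20, oxygen syn to 15-OH | CC1(C)C=CC(=O)[C@]2(COC(=O)[C@@]34C[C@@H](CC[C@@H]23)[C@]2(CO2)[C@H]4O)[C@@H]1C=C | intermediate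
23 | ozone | [O-][O+]=O | starting material
24 | secondary ozonide of 22 (1,2,4-trioxolane at the former vinyl group, epimers at the ring carbon) | CC1(C)C=CC(=O)[C@]2(COC(=O)[C@@]34C[C@@H](CC[C@@H]23)[C@]2(CO2)[C@H]4O)[C@@H]1C1OCOO1 | intermediate
25 | CNP0537841.1: (5R,8S,9S,10S,13R,15S,16S)-15-hydroxy-16,17-epoxy-1-oxo-6,7-seco-ent-kaur-2-en-6-al 7,20-lactone | CC1(C)C=CC(=O)[C@]2(COC(=O)[C@@]34C[C@@H](CC[C@@H]23)[C@]2(CO2)[C@H]4O)[C@@H]1C=O | target

**Step count and risks**

Total steps: 9. Longest linear sequence: 9 (fully linear from 1).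

The three steps most likely to fail are steps 3, 4 and 7.

Step 3 is the proposed new annulation. Three things are untested: C–C bond formation at a hindered tertiary enolate carbon, survival of the masked alkylidene during hydride reduction, and the facial selectivity at C10. The fallback uses known chemistry only, sets out from 5 and comes back at 9. The sodium enolate of 5 is C-alkenylated with diethyl (ethoxymethylene)malonate by addition–elimination to give the alkylidene malonate aldehyde F1. Sodium triacetoxyborohydride then reduces only the aldehyde to the hydroxy diester F2. TsOH in warm toluene closes the lactone through the cis ester to give the lactone ethyl ester F3. Me3SnOH in 1,2-dichloroethane at 80 °C cleaves the remaining ethyl ester to 9.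

Step 4 is the Diels–Alder reaction. The β-carbon of the dienophile is neopentyl, and the facial selectivity rests only on the size difference between the C1 carbonyl and the C5 vinyl/CMe2 side. The fallback builds ring C stepwise, sets out from 9 and comes back at 11. Hosomi–Sakurai conjugate allylation (allyltrimethylsilane, TiCl4, −78 °C) at C9 from the same open face gives the 9-allyl malonic half-acid F4. Heating in toluene decarboxylates it to the 9-allyl lactone F5. LDA and allyl bromide give the 8,9-diallyl lactone F6. LDA then CO2 carboxylates C8 anti to the C9 allyl group to give the diallyl acid F7. Ring-closing metathesis with Grubbs II catalyst (the hindered C5 vinyl group is a spectator) closes the cyclohexene to 11.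

Step 7 is the radical enyne cyclisation. The risks are simple hydrostannation without ring closure, and 6-endo or rearranged bicyclo[2.2.2] product. The fallback sets out from 17 and comes back at 20 in one operation with no new compound. It is a palladium-catalysed reductive enyne cyclisation (Pd2(dba)3·CHCl3, P(o-tol)3, AcOH, Et3SiH, PhMe): hydropalladation of the alkyne, 5-exo carbopalladation of C12=C13, and silane reduction of the alkyl–palladium.

**Further compounds**

F1 | step 3 | alkylidene malonate aldehyde: diethyl 2-{[(1S,6R)-6-ethenyl-1-formyl-5,5-dimethyl-2-oxocyclohex-3-en-1-yl]methylidene}propanedioate | CC1(C)C=CC(=O)[C@@](C=O)(C=C(C(=O)OCC)C(=O)OCC)[C@@H]1C=C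
F2 | step 3 | hydroxy diester: diethyl 2-{[(1S,6R)-6-ethenyl-1-(hydroxymethyl)-5,5-dimethyl-2-oxocyclohex-3-en-1-yl]methylidene}propanedioate | CC1(C)C=CC(=O)[C@@](CO)(C=C(C(=O)OCC)C(=O)OCC)[C@@H]1C=C
F3 | step 3 | lactone ethyl ester: ethyl ester of 9 | CC1(C)C=CC(=O)[C@]2(COC(=O)C(C(=O)OCC)=C2)[C@@H]1C=C
F4 | step 4 | 9-allyl malonic half-acid (C8 epimers) | CC1(C)C=CC(=O)[C@]2(COC(=O)C(C(=O)O)[C@H]2CC=C)[C@@H]1C=C
F5 | step 4 | 9-allyl lactone | CC1(C)C=CC(=O)[C@]2(COC(=O)C[C@H]2CC=C)[C@@H]1C=C
F6 | step 4 | 8,9-diallyl lactone (C8 epimers) | CC1(C)C=CC(=O)[C@]2(COC(=O)C(CC=C)[C@H]2CC=C)[C@@H]1C=C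
F7 | step 4 | diallyl acid: 8-allyl-8-carboxy-9-allyl lactone with the allyl groups cis | CC1(C)C=CC(=O)[C@]2(COC(=O)[C@](CC=C)(C(=O)O)[C@H]2CC=C)[C@@H]1C=C
F0 | step 7 | none | none
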